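**Retrosynthetic overview**
- The aryl allyl ether (C1–O) is made last, by Mitsunobu coupling of the (E)-allylic alcohol with 4-hydroxy-5-methylcoumarin; the coumarin ring is bought intact.
- The only carbocycle (C6–C7–C8–C9–C10–C11) is closed at C8–C9 by Mn(OAc)3/Cu(OAc)2 oxidative 6-endo radical cyclization of an acyclic β-keto ester onto an isopropenyl group. The same step creates the C7=C15 exocyclic methylene, and the C9 ester is then removed by Krapcho decarboxylation.
- Feature the strategy rests on: the single stereocentre C6, with its C7(=CH2)–C8 unit, its C5–C4–C3(Me) arm and its C11–C10 arm, is C5 of (S)-carvone. Isopropenyl becomes C7/C8/C15, gem-dimethylated carvone C6 becomes C11, carvone C1 becomes C10, and carvone C4/C3/C2(Me) become C5/C4/C3(Me) once the carvone C1–C2 bond is cut.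
- The acyclic precursor comes from double α′-methylation, conjugate reduction, Rubottom oxidation and Pb(OAc)4 ketol cleavage. Horner–Wadsworth–Emmons olefination adds C1–C2, and the hindered C10 ester is taken through the aldehyde to the β-keto ester by acetate aldol and oxidation, a detour that avoids a Claisen condensation on a neopentyl-type ester.
- Ring order: the carvone ring is opened in step 5 and the cyclohexanone ring of the target is closed in step 12.

Key step: step 12

Assumption: triethyl phosphonoacetate, methyl acetate and 4-hydroxy-5-methylcoumarin are bought; terpenoid carbons carry farnesane numbers (OCH2 = C1, ring CH = C6, C(=CH2) = C7, ketone = C10, CMe2 = C11, exocyclic CH2 = C15).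

**Route**

Step 1
Reactants: 1 (S)-(+)-carvone
Product: 3 (5S)-2,6-dimethyl-5-(prop-1-en-2-yl)cyclohex-2-en-1-one (6-methylcarvone; both C6 epimers), via cross-conjugated lithium dienolate of carvone 2 (not isolated)
Conditions: LiN(i-Pr)2 (1.1 equiv), THF, −78 °C; MeI, −78 → 0 °C
Reagents that add atoms: iodomethane, CI
Why: Kinetic deprotonation removes the α′ proton at carvone C6 and the cross-conjugated enolate is C-methylated (enolate alkylation); the new C6 centre is left uncontrolled because step 2 makes it quaternary.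

Step 2
Reactants: 3 6-methylcarvone
Product: 5 (5R)-2,6,6-trimethyl-5-(prop-1-en-2-yl)cyclohex-2-en-1-one (6,6-dimethylcarvone), via cross-conjugated lithium dienolate of 6-methylcarvone 4 (not isolated)
Conditions: LiN(i-Pr)2 (1.2 equiv), THF, −78 → −30 °C; MeI, DMPU, −78 → 0 °C
Reagents that add atoms: iodomethane, CI
Why: A second kinetic α′-enolate alkylation installs the gem-dimethyl group (future C11); C5 is β to the carbonyl and is not touched, its descriptor changing from S to R only through the priority rules.

Step 3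
Reactants: 5 6,6-dimethylcarvone
Product: 7 trimethyl{[(5R)-2,6,6-trimethyl-5-(prop-1-en-2-yl)cyclohex-1-en-1-yl]oxy}silane, via tetrasubstituted lithium enolate 6 (not isolated)
Conditions: LiBH(s-Bu)3 (1.1 equiv), THF, −78 °C; Me3SiCl, Et3N, −78 → 0 °C; non-aqueous work-up
Reagents that add atoms: chlorotrimethylsilane, C[Si](C)(C)Cl
Why: The bulky borohydride adds hydride 1,4 to the enone, whose β-carbon is unsubstituted and whose carbonyl is shielded by the quaternary neighbour, and the regiodefined enolate is O-silylated (conjugate reduction with enolate trapping); no stereocentre is formed.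

Step 4
Reactants: 7 silyl enol ether
Product: 9 (3R)-6-hydroxy-2,2,6-trimethyl-3-(prop-1-en-2-yl)cyclohexan-1-one (both C6 epimers), via α-trimethylsilyloxy ketone 8 (not isolated)
Conditions: mCPBA (1.0 equiv), NaHCO3, CH2Cl2, −20 → 0 °C; then Bu4NF, THF, 0 °C
Reagents that add atoms: meta-chloroperoxybenzoic acid, O=C(OO)c1cccc(Cl)c1
Why: Rubottom oxidation, in which the electron-rich tetrasubstituted enol ether is epoxidized much faster than the 1,1-disubstituted isopropenyl alkene and the silyloxy epoxide rearranges to the α-silyloxy ketone; the carbinol configuration is irrelevant because that carbon becomes a ketone in step 5.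

Step 5
Reactants: 9 α-hydroxy ketone
Product: 10 methyl (3R)-2,2-dimethyl-6-oxo-3-(prop-1-en-2-yl)heptanoate
Conditions: Pb(OAc)4 (1.1 equiv), MeOH/PhH 1:1, 0 °C → rt
Reagents that add atoms: methanol, CO
Why: Criegee-type oxidative cleavage of the α-ketol through its methanol hemiketal cuts the carvone C1–C2 bond, giving the methyl ester (C10) and the methyl ketone (C3) without touching C6.

Step 6
Reactants: 10 keto ester; 11 triethyl phosphonoacetate
Product: 12 1-ethyl 8-methyl (2E,6R)-3,7,7-trimethyl-6-(prop-1-en-2-yl)oct-2-enedioate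
Conditions: NaH, 11, THF, 0 °C; then 10, 0 °C → reflux; minor Z isomer removed by chromatography
Reagents that add atoms: none
Why: Horner–Wadsworth–Emmons olefination of the unhindered methyl ketone (the neopentyl ester is inert) adds C1–C2; reversible adduct formation is expected to favour the E alkene, with the ester trans to the larger chain.

Step 7
Reactants: 12 diester
Product: 13 (2E,6R)-3,7,7-trimethyl-6-(prop-1-en-2-yl)oct-2-ene-1,8-diol
Conditions: i-Bu2AlH (6 equiv), CH2Cl2, −78 → 0 °C; aqueous potassium sodium tartrate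
Reagents that add atoms: none
Why: Exhaustive aluminium hydride reduction takes the enoate 1,2 to the allylic alcohol and the hindered ester to the neopentyl alcohol, so no selectivity between the two esters is required.

Step 8
Reactants: 13 diol
Product: 14 (3R,6E)-8-[(tert-butyldiphenylsilyl)oxy]-2,2,6-trimethyl-3-(prop-1-en-2-yl)oct-6-en-1-ol
Conditions: t-BuPh2SiCl (1.05 equiv), imidazole, CH2Cl2, −20 → 0 °C
Reagents that add atoms: tert-butyl(chloro)diphenylsilane, CC(C)(C)[Si](Cl)(c1ccccc1)c1ccccc1
Why: Silylation with a bulky silyl chloride selects the unhindered allylic primary alcohol over the neopentyl alcohol that sits between a quaternary and a tertiary carbon.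

Step 9
Reactants: 14 mono-silyl ether
Product: 15 (3R,6E)-8-[(tert-butyldiphenylsilyl)oxy]-2,2,6-trimethyl-3-(prop-1-en-2-yl)oct-6-enal
Conditions: Dess–Martin periodinane, NaHCO3, CH2Cl2, 0 °C → rt
Reagents that add atoms: none
Why: Dess–Martin oxidation gives the non-enolizable neopentyl aldehyde under buffered conditions that spare the silyl ether and both alkenes.

Step 10
Reactants: 15 aldehyde; 16 methyl acetate
Product: 17 methyl (5R,8E)-10-[(tert-butyldiphenylsilyl)oxy]-3-hydroxy-4,4,8-trimethyl-5-(prop-1-en-2-yl)dec-8-enoate (both C3 epimers)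
Conditions: LiN(i-Pr)2, 16, THF, −78 °C; then 15, −78 °C; aqueous NH4Cl
Reagents that add atoms: none
Why: Aldol addition of the lithium enolate of methyl acetate to the hindered but highly electrophilic, non-enolizable aldehyde introduces C9 and the ester; the carbinol centre is left uncontrolled because step 11 oxidizes it.

Step 11
Reactants: 17 β-hydroxy ester
Product: 18 methyl (5R,8E)-10-[(tert-butyldiphenylsilyl)oxy]-4,4,8-trimethyl-3-oxo-5-(prop-1-en-2-yl)dec-8-enoate
Conditions: Dess–Martin periodinane, NaHCO3, CH2Cl2, 0 °C → rt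
Reagents that add atoms: none
Why: Dess–Martin oxidation of the secondary alcohol gives the β-keto ester (cyclization precursor) without over-oxidizing the active methylene.

Step 12
Reactants: 18 β-keto ester
Product: 19 methyl (4R)-4-[(3E)-5-[(tert-butyldiphenylsilyl)oxy]-3-methylpent-3-en-1-yl]-3,3-dimethyl-5-methylidene-2-oxocyclohexane-1-carboxylate (both C1 epimers)
Conditions: Mn(OAc)3·2H2O (2.1 equiv), Cu(OAc)2·H2O (1.0 equiv, about 0.1 M), degassed AcOH, 25 °C
Reagents that add atoms: none
Why: Mn(OAc)3 forms the manganese enolate of the β-keto ester and electron transfer to trivalent manganese gives the electrophilic C9 radical, which adds to the unsubstituted CH2 terminus (C8) of the isopropenyl group, after which Cu(OAc)2 captures the tertiary C7 radical as an alkylcopper species that loses a β-hydrogen from the methyl group to give the C7=C15 methylene, two equivalents of trivalent manganese being consumed while divalent copper is regenerated. The closest known reaction type is the Mn(OAc)3/Cu(OAc)2 oxidative free-radical cyclization of unsaturated β-keto esters to 2-carbomethoxy methylenecyclohexanones. The single ring closes in the 6-endo-trig mode, with C8–C9 as the only new skeletal bond. The only new stereocentre, the ester-bearing C9, is uncontrolled and need not be controlled because it is enolizable and is erased in step 13, while C6 is β to the ketone, carries no acidic hydrogen and keeps the carvone configuration. Three selectivities are needed: 6-endo over 5-exo attack, secured by the ketone lying inside the forming ring together with the 1,1-disubstituted acceptor; exocyclic over endocyclic alkene, secured by copper-mediated elimination toward the least hindered β-hydrogen; and oxidation of the C7 radical before it can add to the C2=C3 alkene, secured by a full equivalent of Cu(OAc)2 at about 0.1 M. Further oxidation of the still enolizable product is held back by using only two equivalents of Mn(OAc)3 and quenching when its brown colour has faded.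

Step 13
Reactants: 19 cyclic β-keto ester
Product: 20 (3R)-3-[(3E)-5-[(tert-butyldiphenylsilyl)oxy]-3-methylpent-3-en-1-yl]-2,2-dimethyl-4-methylidenecyclohexan-1-one
Conditions: LiCl, H2O (2 equiv), DMSO, 140 °C
Reagents that add atoms: none
Why: Krapcho dealkoxycarbonylation (chloride attacks the ester methyl, the β-keto carboxylate loses CO2) under neutral conditions that should leave the exocyclic alkene and the non-enolizable C6 centre unchanged.

Step 14
Reactants: 20 silyl ether ketone
Product: 21 (3R)-3-[(3E)-5-hydroxy-3-methylpent-3-en-1-yl]-2,2-dimethyl-4-methylidenecyclohexan-1-one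
Conditions: Bu4NF, THF, 0 °C → rt
Reagents that add atoms: none
Why: Fluoride-mediated desilylation frees the allylic alcohol; the ketone has no epimerizable stereocentre next to it.

Step 15
Reactants: 21 allylic alcohol; 22 4-hydroxy-5-methylcoumarin
Product: 23 4-{[(2E)-5-[(1R)-2,2-dimethyl-6-methylidene-3-oxocyclohexyl]-3-methylpent-2-en-1-yl]oxy}-5-methyl-2H-chromen-2-one (target)
Conditions: PPh3, i-PrO2CN=NCO2i-Pr, THF, 0 °C → rt
Reagents that add atoms: none
Why: Mitsunobu etherification, in which the acidic 4-hydroxycoumarin is alkylated on oxygen by direct SN2 displacement of the primary allylic oxyphosphonium ion, so the E alkene is kept.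

**Compound list**

1 | (S)-(+)-carvone, (5S)-2-methyl-5-(prop-1-en-2-yl)cyclohex-2-en-1-one | CC1=CC[C@@H](CC1=O)C(C)=C | starting material
2 | cross-conjugated lithium dienolate of 1 (O–Li on C1, C1=C6 and C2=C3 double bonds, C5 as in 1) | CC1=CC[C@@H](C=C1O[Li])C(C)=C | intermediate
3 | (5S)-2,6-dimethyl-5-(prop-1-en-2-yl)cyclohex-2-en-1-one, C6 epimers | CC1=CC[C@@H](C(C)C1=O)C(C)=C | intermediate
4 | cross-conjugated lithium dienolate of 3 (O–Li on C1, C1=C6 and C2=C3 double bonds, C5 as in 1) | CC1=CC[C@@H](C(C)=C1O[Li])C(C)=C | intermediate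
5 | (5R)-2,6,6-trimethyl-5-(prop-1-en-2-yl)cyclohex-2-en-1-one | CC1=CC[C@@H](C(C)(C)C1=O)C(C)=C | intermediate
6 | lithium (5R)-2,6,6-trimethyl-5-(prop-1-en-2-yl)cyclohex-1-en-1-olate | CC1=C(O[Li])C(C)(C)[C@H](CC1)C(C)=C | intermediate
7 | trimethyl{[(5R)-2,6,6-trimethyl-5-(prop-1-en-2-yl)cyclohex-1-en-1-yl]oxy}silane | CC1=C(O[Si](C)(C)C)C(C)(C)[C@H](CC1)C(C)=C | intermediate
8 | (3R)-2,2,6-trimethyl-3-(prop-1-en-2-yl)-6-[(trimethylsilyl)oxy]cyclohexan-1-one, C6 epimers | CC1(O[Si](C)(C)C)CC[C@H](C(C)=C)C(C)(C)C1=O | intermediate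
9 | (3R)-6-hydroxy-2,2,6-trimethyl-3-(prop-1-en-2-yl)cyclohexan-1-one, C6 epimers | CC1(O)CC[C@H](C(C)=C)C(C)(C)C1=O | intermediate
10 | methyl (3R)-2,2-dimethyl-6-oxo-3-(prop-1-en-2-yl)heptanoate | COC(=O)C(C)(C)[C@H](CCC(C)=O)C(C)=C | intermediate
11 | triethyl phosphonoacetate | CCOC(=O)CP(=O)(OCC)OCC | starting material
12 | 1-ethyl 8-methyl (2E,6R)-3,7,7-trimethyl-6-(prop-1-en-2-yl)oct-2-enedioate | CCOC(=O)/C=C(\C)CC[C@H](C(C)=C)C(C)(C)C(=O)OC | intermediate
13 | (2E,6R)-3,7,7-trimethyl-6-(prop-1-en-2-yl)oct-2-ene-1,8-diol | OC/C=C(\C)CC[C@H](C(C)=C)C(C)(C)CO | intermediate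
14 | (3R,6E)-8-[(tert-butyldiphenylsilyl)oxy]-2,2,6-trimethyl-3-(prop-1-en-2-yl)oct-6-en-1-ol | OCC(C)(C)[C@H](CC/C(C)=C/CO[Si](c1ccccc1)(c1ccccc1)C(C)(C)C)C(C)=C | intermediate
15 | (3R,6E)-8-[(tert-butyldiphenylsilyl)oxy]-2,2,6-trimethyl-3-(prop-1-en-2-yl)oct-6-enal | O=CC(C)(C)[C@H](CC/C(C)=C/CO[Si](c1ccccc1)(c1ccccc1)C(C)(C)C)C(C)=C | intermediate
16 | methyl acetate | COC(C)=O | starting material
17 | methyl (5R,8E)-10-[(tert-butyldiphenylsilyl)oxy]-3-hydroxy-4,4,8-trimethyl-5-(prop-1-en-2-yl)dec-8-enoate, C3 epimers | COC(=O)CC(O)C(C)(C)[C@H](CC/C(C)=C/CO[Si](c1ccccc1)(c1ccccc1)C(C)(C)C)C(C)=C | intermediate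
18 | methyl (5R,8E)-10-[(tert-butyldiphenylsilyl)oxy]-4,4,8-trimethyl-3-oxo-5-(prop-1-en-2-yl)dec-8-enoate | COC(=O)CC(=O)C(C)(C)[C@H](CC/C(C)=C/CO[Si](c1ccccc1)(c1ccccc1)C(C)(C)C)C(C)=C | intermediate
19 | methyl (4R)-4-[(3E)-5-[(tert-butyldiphenylsilyl)oxy]-3-methylpent-3-en-1-yl]-3,3-dimethyl-5-methylidene-2-oxocyclohexane-1-carboxylate, C1 epimers | COC(=O)C1CC(=C)[C@@H](CC/C(C)=C/CO[Si](c2ccccc2)(c2ccccc2)C(C)(C)C)C(C)(C)C1=O | intermediate
20 | (3R)-3-[(3E)-5-[(tert-butyldiphenylsilyl)oxy]-3-methylpent-3-en-1-yl]-2,2-dimethyl-4-methylidenecyclohexan-1-one | C=C1CCC(=O)C(C)(C)[C@@H]1CC/C(C)=C/CO[Si](c2ccccc2)(c2ccccc2)C(C)(C)C | intermediate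
21 | (3R)-3-[(3E)-5-hydroxy-3-methylpent-3-en-1-yl]-2,2-dimethyl-4-methylidenecyclohexan-1-one | C=C1CCC(=O)C(C)(C)[C@@H]1CC/C(C)=C/CO | intermediate
22 | 4-hydroxy-5-methylcoumarin | Cc1cccc2oc(=O)cc(O)c12 | starting material
23 | 4-{[(2E)-5-[(1R)-2,2-dimethyl-6-methylidene-3-oxocyclohexyl]-3-methylpent-2-en-1-yl]oxy}-5-methyl-2H-chromen-2-one | C=C1CCC(=O)C(C)(C)[C@@H]1CC/C(C)=C/COc1cc(=O)oc2cccc(C)c12 | target

**Step count**

Total: 15 steps. Longest linear sequence: 15 steps, from 1 to 23.

**Steps most likely to fail**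

Step 12. The cyclized β-keto ester still has an acidic hydrogen between its carbonyls, so it may be oxidized again by trivalent manganese at a rate close to that of the starting material, and material would then be lost to dehydrogenation or coupling. The fallback sets out from 18. Its sodium enolate (NaH, THF, 0 °C) is chlorinated with N-chlorosuccinimide to give methyl (5R,8E)-10-[(tert-butyldiphenylsilyl)oxy]-2-chloro-4,4,8-trimethyl-3-oxo-5-(prop-1-en-2-yl)dec-8-enoate F1. The same Mn(OAc)3/Cu(OAc)2 cyclization in AcOH should then give methyl (4R)-1-chloro-4-[(3E)-5-[(tert-butyldiphenylsilyl)oxy]-3-methylpent-3-en-1-yl]-3,3-dimethyl-5-methylidene-2-oxocyclohexane-1-carboxylate F2, which has no hydrogen left between the carbonyls and cannot be oxidized further. Reductive dechlorination with Zn in AcOH at room temperature comes back to the route at 19.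

Step 5. The ketone of 9 lies between two fully substituted carbons, so the hemiketal that the lead reagent needs may form too slowly; the cleavage may stall and forcing it may start oxidation of the isopropenyl group. The fallback sets out from 9 and replaces ketol cleavage by glycol cleavage. LiAlH4 in Et2O at 0 °C reduces the ketone to (4R)-1,3,3-trimethyl-4-(prop-1-en-2-yl)cyclohexane-1,2-diol F3 (diastereomer mixture). NaIO4 in THF/H2O cleaves it to (3R)-2,2-dimethyl-6-oxo-3-(prop-1-en-2-yl)heptanal F4. Pinnick oxidation (NaClO2, NaH2PO4, 2-methylbut-2-ene, t-BuOH/H2O) gives (3R)-2,2-dimethyl-6-oxo-3-(prop-1-en-2-yl)heptanoic acid F5, and Me3SiCHN2 in MeOH/toluene esterifies it, coming back to the route at 10.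

Step 15. The coumarin is an ambident nucleophile and its 4-oxygen is crowded by the peri 5-methyl group, so under Mitsunobu conditions alkylation may drift to the lactone carbonyl oxygen (2-alkoxychromone) or to C3. The fallback sets out from 21. CBr4 and PPh3 in CH2Cl2 at 0 °C convert it into (3R)-3-[(3E)-5-bromo-3-methylpent-3-en-1-yl]-2,2-dimethyl-4-methylidenecyclohexan-1-one F6. This bromide alkylates the potassium salt of 22 (K2CO3, acetone, reflux), the standard way to 4-allyloxycoumarins, coming back to the route at 23.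

Further compounds
F1 | step 12 | methyl (5R,8E)-10-[(tert-butyldiphenylsilyl)oxy]-2-chloro-4,4,8-trimethyl-3-oxo-5-(prop-1-en-2-yl)dec-8-enoate, C2 epimers | COC(=O)C(Cl)C(=O)C(C)(C)[C@H](CC/C(C)=C/CO[Si](c1ccccc1)(c1ccccc1)C(C)(C)C)C(C)=C
F2 | step 12 | methyl (4R)-1-chloro-4-[(3E)-5-[(tert-butyldiphenylsilyl)oxy]-3-methylpent-3-en-1-yl]-3,3-dimethyl-5-methylidene-2-oxocyclohexane-1-carboxylate, C1 epimers | COC(=O)C1(Cl)CC(=C)[C@@H](CC/C(C)=C/CO[Si](c2ccccc2)(c2ccccc2)C(C)(C)C)C(C)(C)C1=O
F3 | step 5 | (4R)-1,3,3-trimethyl-4-(prop-1-en-2-yl)cyclohexane-1,2-diol, diastereomer mixture | CC1(O)CC[C@H](C(C)=C)C(C)(C)C1O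
F4 | step 5 | (3R)-2,2-dimethyl-6-oxo-3-(prop-1-en-2-yl)heptanal | O=CC(C)(C)[C@H](CCC(C)=O)C(C)=C
F5 | step 5 | (3R)-2,2-dimethyl-6-oxo-3-(prop-1-en-2-yl)heptanoic acid | OC(=O)C(C)(C)[C@H](CCC(C)=O)C(C)=C
F6 | step 15 | (3R)-3-[(3E)-5-bromo-3-methylpent-3-en-1-yl]-2,2-dimethyl-4-methylidenecyclohexan-1-one | C=C1CCC(=O)C(C)(C)[C@@H]1CC/C(C)=C/CBr
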